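**Retrosynthetic overview**

- The target is (5S)-2-[(12Z)-heptadec-12-en-1-yl]-5-hydroxy-5,6,7,8-tetrahydro-4H-chromen-4-one; the last operations are removal of a C3 bromine and of a C5 silyl ether.
- The strategy rests on one feature. Take the lone CH carbon C3 out of the pyranone ring O1–C2–C3–C4–C4a–C8a and the five atoms left, O1–C2–C4–C4a–C8a, are a furan that carries oxygen on a β-carbon. The pyranone is therefore cut at C2–C3 and C3–C4 into a 3-silyloxy-tetrahydrobenzofuran and one carbene carbon (CBr2).
- The silyloxyfuran comes from a 2-alkyl-6,7-dihydrobenzofuran-3,4(2H,5H)-dione by enol silylation, CBS reduction of the C4 ketone (the only stereocentre) and O-silylation.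
- The side chain is joined at furanone C2 by aldol condensation with (12Z)-heptadec-12-enal and conjugate reduction. The aldehyde comes from a Z-selective Wittig reaction of the 12-bromododecan-1-ol phosphonium salt with pentanal, and the furandione from cyclohexane-1,3-dione and chloroacetyl chloride.
- Ring order: carbocycle (purchased), then the furanone ring (step 2), then the pyranone ring by enlargement of the furan (step 11).

Key step: step 11

Remark: furans are numbered as 1-benzofurans (O1, C2, C3, C3a, C4–C7, C7a) and pyranones as chromenes (O1, C2, C3, C4, C4a, C5–C8, C8a). The exocyclic alkene of 12 is assumed Z; its geometry is removed in step 7 and does not matter.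

**Route**

Step 1
Reactants: 1 cyclohexane-1,3-dione; 2 chloroacetyl chloride
Product: 3 3-oxocyclohex-1-en-1-yl chloroacetate
Conditions: pyridine (1.1 equiv), CH2Cl2, 0 °C
Reagents that add atoms: none
Why: O-acylation of the enol of a cyclic 1,3-dione by an acid chloride under amine base (enol ester formation) is fast and selective for oxygen.

Step 2
Reactants: 3 3-oxocyclohex-1-en-1-yl chloroacetate
Product: 5 6,7-dihydro-1-benzofuran-3,4(2H,5H)-dione, via 2-(chloroacetyl)cyclohexane-1,3-dione 4 (not isolated)
Conditions: AlCl3 (2.2 equiv), ClCH2CH2Cl, rt to 40 °C; aq. HCl work-up; then Et3N (1.2 equiv), CH2Cl2, 0 °C to rt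
Reagents that add atoms: none
Why: A Lewis-acid O-to-C acyl shift (Fries-type rearrangement of a dione enol ester) should give the 2-acyl triketone, whose enol oxygen then displaces the α-chloride in a 5-exo-tet O-alkylation, as in coumaranone formation from 2-(chloroacetyl)phenols.

Step 3
Reactants: 6 12-bromododecan-1-ol
Product: 7 (12-hydroxydodecyl)triphenylphosphonium bromide
Conditions: PPh3 (1.1 equiv), MeCN, reflux
Reagents that add atoms: triphenylphosphine, c1ccc(cc1)P(c1ccccc1)c1ccccc1
Why: SN2 quaternisation of a primary alkyl bromide by triphenylphosphine.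

Step 4
Reactants: 7 (12-hydroxydodecyl)triphenylphosphonium bromide; 8 pentanal
Product: 10 (12Z)-heptadec-12-en-1-ol, via sodium alkoxide ylide 9 (not isolated)
Conditions: NaHMDS (2.05 equiv), THF, 0 °C; then 8, −78 °C to rt; H2O
Reagents that add atoms: none
Why: A lithium-free Wittig reaction of an unstabilised ylide with an aldehyde under kinetic control should give the Z-alkene through the cis-oxaphosphetane, the second equivalent of base holding the remote hydroxyl as its alkoxide.

Step 5
Reactants: 10 (12Z)-heptadec-12-en-1-ol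
Product: 11 (12Z)-heptadec-12-enal
Conditions: TEMPO (10 mol%), PhI(OAc)2 (1.1 equiv), CH2Cl2, rt
Reagents that add atoms: none
Why: Oxoammonium-catalysed (TEMPO) oxidation of a primary alcohol stops at the aldehyde and should neither touch nor isomerise the Z-alkene.

Step 6
Reactants: 5 6,7-dihydro-1-benzofuran-3,4(2H,5H)-dione; 11 (12Z)-heptadec-12-enal
Product: 12 (2Z)-2-[(12Z)-heptadec-12-en-1-ylidene]-6,7-dihydro-1-benzofuran-3,4(2H,5H)-dione
Conditions: piperidine (0.2 equiv), AcOH (0.2 equiv), toluene, 4 Å MS, rt to 50 °C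
Reagents that add atoms: none
Why: Knoevenagel-type aldol condensation: the C2 methylene of a furan-3(2H)-one is the most acidic site because its enolate is an aromatic 3-furanolate, and it should condense with the aldehyde (through its iminium ion) as coumaranones do in aurone synthesis.

Step 7
Reactants: 12 (2Z)-2-[(12Z)-heptadec-12-en-1-ylidene]-6,7-dihydro-1-benzofuran-3,4(2H,5H)-dione
Product: 13 2-[(12Z)-heptadec-12-en-1-yl]-6,7-dihydro-1-benzofuran-3,4(2H,5H)-dione (racemic at C2)
Conditions: [(Ph3P)CuH]6 (0.2 equiv), H2O (2 equiv), degassed benzene/THF, rt, under argon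
Reagents that add atoms: none
Why: Stryker conjugate reduction: the copper hydride should deliver hydride only to the unhindered β-carbon of the exocyclic enone, which releases an aromatic furanolate, and leave the isolated Z-alkene and both carbonyl groups alone.

Step 8
Reactants: 13 2-[(12Z)-heptadec-12-en-1-yl]-6,7-dihydro-1-benzofuran-3,4(2H,5H)-dione
Product: 14 3-[(tert-butyldimethylsilyl)oxy]-2-[(12Z)-heptadec-12-en-1-yl]-6,7-dihydro-1-benzofuran-4(5H)-one
Conditions: TBSOTf (1.1 equiv), Et3N (1.5 equiv), CH2Cl2, −78 to 0 °C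
Reagents that add atoms: tert-butyldimethylsilyl trifluoromethanesulfonate, CC(C)(C)[Si](C)(C)OS(=O)(=O)C(F)(F)F
Why: Soft enolisation and O-silylation of a furan-3(2H)-one gives the aromatic 3-silyloxyfuran; C2–H is far more acidic than C5–H2, so the C4 ketone should stay free and the C2 stereocentre of 13 is erased.

Step 9
Reactants: 14 3-[(tert-butyldimethylsilyl)oxy]-2-[(12Z)-heptadec-12-en-1-yl]-6,7-dihydro-1-benzofuran-4(5H)-one
Product: 15 (4S)-3-[(tert-butyldimethylsilyl)oxy]-2-[(12Z)-heptadec-12-en-1-yl]-4,5,6,7-tetrahydro-1-benzofuran-4-ol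
Conditions: (R)-2-methyl-CBS-oxazaborolidine (0.2 equiv), catecholborane (1.5 equiv), toluene, −78 to −40 °C; MeOH, then pH 7 buffer and dilute NaOH wash
Reagents that add atoms: none
Why: Corey–Bakshi–Shibata reduction: with the furyl side as the large group and C5H2 as the small one, the (R)-oxazaborolidine should deliver hydride to the Re face of C4 and set the (4S) carbinol, and catecholborane at low temperature does not hydroborate the Z-alkene.

Step 10
Reactants: 15 (4S)-3-[(tert-butyldimethylsilyl)oxy]-2-[(12Z)-heptadec-12-en-1-yl]-4,5,6,7-tetrahydro-1-benzofuran-4-ol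
Product: 16 (4S)-3,4-bis[(tert-butyldimethylsilyl)oxy]-2-[(12Z)-heptadec-12-en-1-yl]-4,5,6,7-tetrahydro-1-benzofuran
Conditions: TBSOTf (1.2 equiv), 2,6-lutidine (2 equiv), CH2Cl2, −78 °C
Reagents that add atoms: tert-butyldimethylsilyl trifluoromethanesulfonate, CC(C)(C)[Si](C)(C)OS(=O)(=O)C(F)(F)F
Why: Silylation of a secondary alcohol with a silyl triflate under buffered low-temperature conditions does not break the C4–O bond, so the (4S) configuration is kept and ionisation of the furylic alcohol is avoided.

Step 11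
Reactants: 16 (4S)-3,4-bis[(tert-butyldimethylsilyl)oxy]-2-[(12Z)-heptadec-12-en-1-yl]-4,5,6,7-tetrahydro-1-benzofuran
Product: 19 (5S)-3-bromo-5-[(tert-butyldimethylsilyl)oxy]-2-[(12Z)-heptadec-12-en-1-yl]-5,6,7,8-tetrahydro-4H-chromen-4-one, via dibromocyclopropane adduct 17 (not isolated), via silyloxypyrylium bromide 18 (not isolated)
Conditions: CHBr3 (1.2 equiv), KOtBu (2.4 equiv, added in portions), pentane, −30 to 0 °C
Reagents that add atoms: bromoform, BrC(Br)Br
Why: Proposed new method: α-elimination of bromoform gives singlet dibromocarbene, an electrophile that should add in a concerted [2+1] fashion across C2=C3 of the furan, whose C2 terminus is at once a furan α-carbon and the β-carbon of a silyl enol ether, to give the dibromocyclopropane 17. Disrotatory electrocyclic opening of 17 with loss of bromide breaks the old C2–C3 bond and, pushed by the lone pairs of O1 and of the siloxy oxygen, gives the aromatic 3-bromo-4-silyloxypyrylium salt 18, which passes its silyl group to tert-butoxide and leaves the 4-pyranone; the net result is the two new bonds C2–C3 and C3–C4 (chromene numbering) around the inserted carbon. The closest known reaction types are the dihalocarbene one-carbon ring expansion of cyclic silyl enol ethers to 2-halo-enones and the Ciamician–Dennstedt expansion of pyrroles and indoles to 3-halopyridines and 3-haloquinolines; a 3-silyloxyfuran has not been used in this way. The six-membered ring arises by enlargement of the five-membered ring (cheletropic addition, then electrocyclic opening) and not by a cyclisation, so no exo or endo closure mode is involved. No stereocentre is created, and the C5 silyloxy centre (C4 of 16) takes no part in any bond change and should be carried through unchanged. The step needs site-selectivity for the furan C2=C3 bond over the remote Z-alkene and over C3a=C7a, which the double oxygen donation into C2=C3 should provide when the carbene is kept limiting at low temperature in a non-polar medium that also slows attack of alkoxide on the enol silyl ether.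

Step 12
Reactants: 19 (5S)-3-bromo-5-[(tert-butyldimethylsilyl)oxy]-2-[(12Z)-heptadec-12-en-1-yl]-5,6,7,8-tetrahydro-4H-chromen-4-one
Product: 20 (5S)-5-[(tert-butyldimethylsilyl)oxy]-2-[(12Z)-heptadec-12-en-1-yl]-5,6,7,8-tetrahydro-4H-chromen-4-one
Conditions: Pd(OAc)2 (5 mol%), PPh3 (10 mol%), HCO2H (2 equiv), Et3N (3 equiv), DMF, 60 °C
Reagents that add atoms: none
Why: Palladium-catalysed hydrodehalogenation: oxidative addition into the C3–Br bond of the electron-poor bromopyranone, formate exchange with decarboxylation to a palladium hydride, and reductive elimination should put hydrogen at C3 without touching the isolated alkene, the silyl ether or the C5 centre.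

Step 13
Reactants: 20 (5S)-5-[(tert-butyldimethylsilyl)oxy]-2-[(12Z)-heptadec-12-en-1-yl]-5,6,7,8-tetrahydro-4H-chromen-4-one
Product: 21 (5S)-2-[(12Z)-heptadec-12-en-1-yl]-5-hydroxy-5,6,7,8-tetrahydro-4H-chromen-4-one
Conditions: HF·pyridine, THF/pyridine, 0 °C to rt
Reagents that add atoms: none
Why: Fluoride-driven cleavage of the Si–O bond (desilylation) under buffered conditions leaves the C5–O bond, and so the (5S) configuration, intact and avoids base-induced opening of the pyranone.

**Compound list**

1 | cyclohexane-1,3-dione | O=C1CCCC(=O)C1 | starting material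
2 | chloroacetyl chloride | ClCC(Cl)=O | starting material
3 | 3-oxocyclohex-1-en-1-yl chloroacetate | O=C1C=C(OC(=O)CCl)CCC1 | intermediate
4 | 2-(chloroacetyl)cyclohexane-1,3-dione | O=C(CCl)C1C(=O)CCCC1=O | intermediate (not isolated)
5 | 6,7-dihydro-1-benzofuran-3,4(2H,5H)-dione | O=C1COC2=C1C(=O)CCC2 | intermediate
6 | 12-bromododecan-1-ol | OCCCCCCCCCCCCBr | starting material
7 | (12-hydroxydodecyl)triphenylphosphonium bromide | [Br-].OCCCCCCCCCCCC[P+](c1ccccc1)(c1ccccc1)c1ccccc1 | intermediate
8 | pentanal | CCCCC=O | starting material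
9 | sodium 12-(triphenyl-λ5-phosphanylidene)dodecan-1-olate | [Na+].[O-]CCCCCCCCCCCC=P(c1ccccc1)(c1ccccc1)c1ccccc1 | intermediate (not isolated)
10 | (12Z)-heptadec-12-en-1-ol | CCCC/C=C\CCCCCCCCCCCO | intermediate
11 | (12Z)-heptadec-12-enal | CCCC/C=C\CCCCCCCCCCC=O | intermediate
12 | (2Z)-2-[(12Z)-heptadec-12-en-1-ylidene]-6,7-dihydro-1-benzofuran-3,4(2H,5H)-dione | CCCC/C=C\CCCCCCCCCC/C=C1\OC2=C(C1=O)C(=O)CCC2 | intermediate
13 | 2-[(12Z)-heptadec-12-en-1-yl]-6,7-dihydro-1-benzofuran-3,4(2H,5H)-dione (racemic at C2) | CCCC/C=C\CCCCCCCCCCCC1OC2=C(C1=O)C(=O)CCC2 | intermediate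
14 | 3-[(tert-butyldimethylsilyl)oxy]-2-[(12Z)-heptadec-12-en-1-yl]-6,7-dihydro-1-benzofuran-4(5H)-one | CCCC/C=C\CCCCCCCCCCCc1oc2c(c1O[Si](C)(C)C(C)(C)C)C(=O)CCC2 | intermediate
15 | (4S)-3-[(tert-butyldimethylsilyl)oxy]-2-[(12Z)-heptadec-12-en-1-yl]-4,5,6,7-tetrahydro-1-benzofuran-4-ol | CCCC/C=C\CCCCCCCCCCCc1oc2c(c1O[Si](C)(C)C(C)(C)C)[C@@H](O)CCC2 | intermediate
16 | (4S)-3,4-bis[(tert-butyldimethylsilyl)oxy]-2-[(12Z)-heptadec-12-en-1-yl]-4,5,6,7-tetrahydro-1-benzofuran | CCCC/C=C\CCCCCCCCCCCc1oc2c(c1O[Si](C)(C)C(C)(C)C)[C@@H](O[Si](C)(C)C(C)(C)C)CCC2 | intermediate (key-step precursor)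
17 | (6S)-1,1-dibromo-6,6b-bis[(tert-butyldimethylsilyl)oxy]-1a-[(12Z)-heptadec-12-en-1-yl]-1a,3,4,5,6,6b-hexahydro-1H-cyclopropa[b][1]benzofuran (cis-fused, either face) | CCCC/C=C\CCCCCCCCCCCC12OC3=C(C1(O[Si](C)(C)C(C)(C)C)C2(Br)Br)[C@@H](O[Si](C)(C)C(C)(C)C)CCC3 | intermediate (not isolated)
18 | (5S)-3-bromo-4,5-bis[(tert-butyldimethylsilyl)oxy]-2-[(12Z)-heptadec-12-en-1-yl]-5,6,7,8-tetrahydrochromenylium bromide | CCCC/C=C\CCCCCCCCCCCc1[o+]c2c(c(O[Si](C)(C)C(C)(C)C)c1Br)[C@@H](O[Si](C)(C)C(C)(C)C)CCC2.[Br-] | intermediate (not isolated)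
19 | (5S)-3-bromo-5-[(tert-butyldimethylsilyl)oxy]-2-[(12Z)-heptadec-12-en-1-yl]-5,6,7,8-tetrahydro-4H-chromen-4-one | CCCC/C=C\CCCCCCCCCCCc1oc2c(c(=O)c1Br)[C@@H](O[Si](C)(C)C(C)(C)C)CCC2 | intermediate (key-step product)
20 | (5S)-5-[(tert-butyldimethylsilyl)oxy]-2-[(12Z)-heptadec-12-en-1-yl]-5,6,7,8-tetrahydro-4H-chromen-4-one | CCCC/C=C\CCCCCCCCCCCc1oc2c(c(=O)c1)[C@@H](O[Si](C)(C)C(C)(C)C)CCC2 | intermediate
21 | (5S)-2-[(12Z)-heptadec-12-en-1-yl]-5-hydroxy-5,6,7,8-tetrahydro-4H-chromen-4-one | CCCC/C=C\CCCCCCCCCCCc1cc(=O)c2c(o1)CCC[C@@H]2O | target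

**Step count**

Total: 13 steps. Longest linear sequence: 11 steps (6 to 21 through steps 3–13).

**Steps most likely to fail**

1. Step 11 (proposed new method). The carbene may add to the chain Z-alkene or to C3a=C7a instead of C2=C3. Alternatively, tert-butoxide may strip the enol silyl group first, so that the furanolate is dibromomethylated at C2 instead of being ring-expanded. The fallback uses known chemistry and builds the pyranone by addition of an enol oxygen to an ynone. It sets out from alcohol 10 and dione 1 and comes back to the route at target 21. Alcohol 10 is converted with I2, PPh3 and imidazole into (5Z)-17-iodoheptadec-5-ene F1. F1 alkylates the dianion of propiolic acid (n-BuLi, THF/HMPA) to give (15Z)-icos-15-en-2-ynoic acid F2. Coupling of F2 with 1 (DCC, DMAP; O-acylation followed by DMAP-mediated O-to-C acyl shift) should give 2-[(15Z)-icos-15-en-2-ynoyl]cyclohexane-1,3-dione F3. Its enol oxygen adds to the ynone in a 6-endo-dig oxa-Michael closure (catalytic Et2NH or TfOH) to give 2-[(12Z)-heptadec-12-en-1-yl]-7,8-dihydro-4H-chromene-4,5(6H)-dione F4. Reduction of the C5 ketone of F4 with the (R)-CBS catalyst and catecholborane, the pyranone carbonyl being inert, should give 21.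

2. Step 9. Enantioface discrimination may be poor, or reduction slow, on a ketone that is deactivated as a vinylogous ester and shielded by the neighbouring silyloxy group. The fallback replaces asymmetric reduction by kinetic resolution; it sets out from ketone 14 and comes back at alcohol 15. DIBAL-H (toluene, −78 °C) reduces 14 to racemic 3-[(tert-butyldimethylsilyl)oxy]-2-[(12Z)-heptadec-12-en-1-yl]-4,5,6,7-tetrahydro-1-benzofuran-4-ol F5. Candida antarctica lipase B with vinyl acetate in MTBE should acylate the (R)-enantiomer (Kazlauskas preference for aryl/CH2 carbinols) to (4R)-3-[(tert-butyldimethylsilyl)oxy]-2-[(12Z)-heptadec-12-en-1-yl]-4,5,6,7-tetrahydro-1-benzofuran-4-yl acetate F6. Unreacted (S)-alcohol 15 is then separated by chromatography.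

3. Step 6. The enolisable aldehyde may self-condense, a second furanone may add to the alkylidene product in a Michael reaction, or the exocyclic double bond may migrate into the chain. The fallback is a directed Lewis-acid aldol that never exposes the aldehyde to base; it sets out from 5 and 11 and comes back at 12. Dione 5 is silylated (TBSOTf, Et3N) to 3-[(tert-butyldimethylsilyl)oxy]-6,7-dihydro-1-benzofuran-4(5H)-one F7. A Mukaiyama aldol addition of F7 to 11 (BF3·OEt2, CH2Cl2, −78 °C) at furan C2 gives 2-[(12Z)-1-hydroxyheptadec-12-en-1-yl]-6,7-dihydro-1-benzofuran-3,4(2H,5H)-dione F8 as a diastereomer mixture. Acid-catalysed dehydration of F8 (catalytic TsOH, toluene) gives 12.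

**Further compounds**

F1 | step 11 | (5Z)-17-iodoheptadec-5-ene | CCCC/C=C\CCCCCCCCCCCI
F2 | step 11 | (15Z)-icos-15-en-2-ynoic acid | CCCC/C=C\CCCCCCCCCCCC#CC(=O)O
F3 | step 11 | 2-[(15Z)-icos-15-en-2-ynoyl]cyclohexane-1,3-dione | CCCC/C=C\CCCCCCCCCCCC#CC(=O)C1C(=O)CCCC1=O
F4 | step 11 | 2-[(12Z)-heptadec-12-en-1-yl]-7,8-dihydro-4H-chromene-4,5(6H)-dione | CCCC/C=C\CCCCCCCCCCCc1cc(=O)c2c(o1)CCCC2=O
F5 | step 9 | rac-3-[(tert-butyldimethylsilyl)oxy]-2-[(12Z)-heptadec-12-en-1-yl]-4,5,6,7-tetrahydro-1-benzofuran-4-ol | CCCC/C=C\CCCCCCCCCCCc1oc2c(c1O[Si](C)(C)C(C)(C)C)C(O)CCC2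
F6 | step 9 | (4R)-3-[(tert-butyldimethylsilyl)oxy]-2-[(12Z)-heptadec-12-en-1-yl]-4,5,6,7-tetrahydro-1-benzofuran-4-yl acetate | CCCC/C=C\CCCCCCCCCCCc1oc2c(c1O[Si](C)(C)C(C)(C)C)[C@H](OC(C)=O)CCC2
F7 | step 6 | 3-[(tert-butyldimethylsilyl)oxy]-6,7-dihydro-1-benzofuran-4(5H)-one | CC(C)(C)[Si](C)(C)Oc1coc2c1C(=O)CCC2
F8 | step 6 | 2-[(12Z)-1-hydroxyheptadec-12-en-1-yl]-6,7-dihydro-1-benzofuran-3,4(2H,5H)-dione | CCCC/C=C\CCCCCCCCCCC(O)C1OC2=C(C1=O)C(=O)CCC2
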